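The runs come from a simulation from invented constants; noise was put on by code.

- A ratio of 1.86 of left-handed product to right-handed product (the selectivity factor) stood in the west run at 20.0 min. Both runs charged a racemate, with single-handed free catalyst and a racemization catalyst, and differed in added ligand.

| setting | east | west | flask |
|---|---|---|---|
| left-handed substrate | 0.10 M | 0.10 M | 0.10 M |
| right-handed substrate | 0.10 M | 0.10 M | 0.10 M |
| reagent | 0.40 M | 0.40 M | 0.400 M |
| racemization catalyst | 1 mM | 1 mM | 1.0 mM |
| precatalyst | 0.50 mM | 0.50 mM | 0.50 mM |
| added ligand | 2.4 mM | 3.6 mM | 2.4 mM |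
| remark | the very flask that is asked about, followed so far | run made earlier |  |
| time |  |  | 20 min |

| run | time / min | left-handed product / % | right-handed product / % | left-handed substrate / % |
|---|---|---|---|---|
| east | 0.333 | 0.6 | 0 | 50.6 |
| east | 0.500 | 1.8 | 0.6 | 48.8 |
| east | 0.667 | 2.4 | 0.6 | 48.3 |
| east | 1.00 | 4.0 | 3.0 | 46.8 |
| east | 1.50 | 6.4 | 3.1 | 45.8 |
| east | 2.50 | 9.8 | 5.1 | 42.0 |
| east | 4.00 | 12.6 | 6.8 | 39.2 |
| west | 1.00 | 3.8 | 1.8 | 47.4 |
| west | 3.00 | 8.5 | 5.0 | 42.9 |
| west | 6.00 | 13.6 | 7.1 | 39.9 |
| west | 8.00 | 16.7 | 9.6 | 38.1 |
| west | 12.0 | 21.0 | 10.8 | 33.4 |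
| west | 15.0 | 23.4 | 12.5 | 31.4 |
| west | 20.0 | 28.4 | 15.3 | 27.8 |

(readings scatter by 0.5 percentage points)

- free catalyst is single-handed; left-handed substrate and right-handed substrate are mirror images of each other, charged as a racemate, each of them at the stated concentration
- an excess is the difference of the two amounts in percent of their sum
- an excess is below zero if the other one leads

- left-handed product and right-handed product together, in percent of the left-handed substrate and right-handed substrate charged together, at 20 min
- excess of left-handed product over right-handed product in the product at 20 min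
- whether the exchange between left-handed substrate and right-handed substrate keeps pace with the reaction: how far the product's excess at 20 min gets from its value without exchange to its value with instant exchange (above 80 % keeps pace, below 20 % hardly takes part, else lags behind)

- The puzzle was that left-handed product plus left-handed substrate in the west run at 20.0 min came to 56.2 % of the charge, though 50.0 % was charged as left-handed substrate.
- I followed one molecule. West gave 0.650 of its product as left-handed, and I called this the fork share f, the chance that a substrate molecule that reacts leaves as left-handed product. East read 0.649 at 4.00 min, with c(added ligand) 2.4 mM against 3.6 mM.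
- A racemic substrate pool needs (f − 0.5) of the product to cross from right-handed to left-handed substrate, which in west was 6.5 percentage points. The readings showed 6.2 points crossed, so the puzzle cleared: this was dynamic kinetic resolution.
- With exchange keeping pace, I reckoned the flask's excess as 2f − 1, or 30.0 %.
- The forecast gave 52 % (47 % to 58 %) of product, an excess of 30 % (27 % to 33 %), and keeps pace: “Exchange is therefore fast and keeps pace.”
- The flask gave 54.4 %, an excess of 30.0 %, and keeps pace, at 89 % of the way.

    reagent + free catalyst + right-handed substrate → free catalyst + right-handed product (k = 9.88 L² mol⁻² s⁻¹)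
    left-handed substrate + racemization catalyst ⇌ right-handed substrate + racemization catalyst, rate k2*[racemization catalyst]*[left-handed substrate] forward; the back reaction follows from the equilibrium constant (k = 8.84 L mol⁻¹ s⁻¹)
    reagent + free catalyst + left-handed substrate → free catalyst + left-handed product (k = 18.8 L² mol⁻² s⁻¹)
    reagent → decomposition product (k = 6.07 × 10⁻⁵ s⁻¹)
    free catalyst + added ligand ⇌ idle complex (K = 1360 L mol⁻¹, k = 7.14 L mol⁻¹ s⁻¹)
    precatalyst → free catalyst (k = 0.0226 s⁻¹)

- Applied to 54.4 %, f gave 35.4 % of left-handed product; the flask held 35.4 %, with 73.4 % of the catalyst as idle complex and 26.6 % as free catalyst. The neighbouring flask, with c(added ligand) 1.40 mM, held 40.1 % as free catalyst and reached 66.4 % of product. There f gave 43.2 %, and that flask held 43.0 % of left-handed product.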